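The earlier runs and the new flask were generated by integration with made-up constants; noise was put on by code.

Slowness is where we would begin our reply to your quick question, since the flasks are read at 2.0 h, later than any reading we hold, and the target in the beta run falls faster than in the gamma run.

in all of them: substrate 0.032 M; initiator 10 mol%
- gamma: coupling partner 0.44 equiv; run made earlier
- beta: coupling partner 5.5 equiv; run made earlier
- Sunday's: coupling partner 0.300 equiv; time 2.0 h
- Thursday's: coupling partner 0.400 equiv; time 2.0 h
- Friday's: coupling partner 0.800 equiv; time 2.0 h
- Monday's: coupling partner 4.80 equiv; time 2.0 h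
- Wednesday's: coupling partner 1.20 equiv; time 2.0 h
- Saturday's: coupling partner 1.80 equiv; time 2.0 h

| run | time / min | target / % |
|---|---|---|
| gamma | 8.00 | 18.5 |
| gamma | 20.0 | 20.4 |
| gamma | 40.0 | 18.5 |
| gamma | 60.0 | 17.3 |
| beta | 8.00 | 10.8 |
| beta | 20.0 | 2.7 |
| beta | 40.0 | 0.8 |
| beta | 60.0 | 0.4 |

(each reading ± 0.5 percentage points)



* ranking by amount of target, in percent of the substrate charged, from high to low, at 2.0 h (Sunday's / Thursday's / Friday's / Monday's / Wednesday's / Saturday's)
* the amount of target, in percent of the substrate charged of the flask you put first, at 2.0 h
* the amount of target, in percent of the substrate charged of the flask you put last, at 2.0 h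

In the gamma run, charged with 0.44 equiv of coupling partner, the target stands at 20.4% after 20.0 min and then sinks. Treating that sinking as pseudo-first-order, we read its time constant from the readings, scatter included:

τ = (60.0 min − 20.0 min) / ln(20.4% / 17.3%) = 243 min

This τ, the fade time, is the time in which the target, at the pace read past the highest reading of the gamma run, falls by a factor of e. The same reckoning on the first two readings of the beta run, charged with 5.5 equiv, gives 8.66 min, far shorter than τ, so we expect Monday's, at 4.80 equiv, to end below the last beta reading of 0.4%.

Our own number for the best flask assumes that Friday's, at 0.800 equiv, peaks about where the gamma run did and then fades with τ: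

c(target) ≈ 20.4% · exp(−(2.0 h − 20.0 min) / τ) = 13.5%

Your forecast ranks Friday's > Wednesday's > Thursday's > Sunday's > Saturday's > Monday's, with 17% first and 0.1% last, and it speaks of “a slow, partner-independent loss of target after its peak”. We commit to the same ranking, but its top stands higher than our 13.5%.

The flasks gave Friday's > Wednesday's > Thursday's > Sunday's > Saturday's > Monday's, with 15.4% in Friday's and 0% in Monday's.

    2 first chain carrier → ended chains B (k = 7.00 × 10⁶ M⁻¹ s⁻¹)
    coupling partner + first chain carrier ⇌ target + second chain carrier (K = 0.150, k = 12400 M⁻¹ s⁻¹)
    substrate + initiating radical → capped initiator + first chain carrier (k = 47000 M⁻¹ s⁻¹)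
    2 second chain carrier → ended chains A (k = 5.00 × 10⁶ M⁻¹ s⁻¹)
    substrate + target → side product (k = 0.00716 M⁻¹ s⁻¹)
    substrate + second chain carrier → released group + first chain carrier (k = 6800 M⁻¹ s⁻¹)
    coupling partner + target → over-reaction product (k = 0.0632 M⁻¹ s⁻¹)
    initiator → 2 initiating radical (k = 2.78 × 10⁻⁴ s⁻¹)

At 2.00 h, Friday's had 0.425% of its coupling partner charge left. The same flask read at 50 min held 20.0% of target, and τ from the gamma run carries that to 15.0% at 2.0 h, where Friday's stands at 15.4%.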